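Ring A is numbered as a cyclohex-4-ene-1,3-dione: C1 (ketone between the two quaternary carbons), C2 (Me, O-acyl), C3 (ketone), C4 (=CH), C5 (OMe), C6 (Me, CH2 to ring B); ring B is the aminodienone.
Cuts, in retrosynthetic order: ring-B NH2 back to OMe; the ring-B carbinol back to a phenol (hydroxylative dearomatization); the C2–O ester bond of ring A; then C1–C2 and C5–C6 of ring A together in one anionic [4+2] annulation; last the benzylic C–C bond, back to a phenolic Mannich base.
Enabling feature: C6 of ring A is linked through the CH2 bridge to a ring-B carbon whose neighbour bears oxygen, so C1 can be stored as an aryl ester in a six-membered lactone (O, C1, C6, CH2, two ring-B carbons). Its enolate carbon (C6) and acyl carbon (C1) are the two-atom partner for the four-carbon unit C2–C5 of an acylketene acetal.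
Forward: ring B is built first as a hexasubstituted phenol (directed metalation, Mannich reaction) and closed to the lactone; ring A is annulated onto it; one acyloxylation, one dearomatization and one amination finish.
Stereochemistry: both sec-butyl centers come from (R)-2-methylbutanoic acid; C6 of ring A from a chiral ligand on the lithium enolate in the key step (the epimeric lactone center is erased first); C2 from attack anti to the arylmethyl group; the ring-B carbinol from a chiral iodane.
Key step: step 9

Assumption: (2R)-2-methylbutanoic acid 4 is bought as the single enantiomer (both 2-methylbutanoyl groups of the target are R).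
Assumption: the sense of induction of the chiral ligand (step 9) and of the chiral iodane (step 13) cannot be predicted for these substrates; the ligand enantiomer is chosen to deliver 21, both being equally accessible. For the iodane, the antipode written is assumed to give the configuration needed, and the other antipode is equally accessible.

Step 1
Reactants: 1 2-hydroxy-4,6-dimethoxybenzaldehyde
Product: 2 3,5-dimethoxy-2-methylphenol
Conditions: H2 (3 bar), Pd/C (10 wt %), EtOH, HCl (cat.), 25 °C
Reagents that add atoms: none
Why: Catalytic hydrogenolysis of the electron-rich ortho-hydroxybenzaldehyde (through the benzylic alcohol) should reduce CHO to CH3 and leave the aryl ethers untouched.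

Step 2
Reactants: 2 3,5-dimethoxy-2-methylphenol
Product: 3 (3,5-dimethoxy-2-methylphenoxy)tri(propan-2-yl)silane
Conditions: iPr3SiCl, imidazole, DMF, 25 °C
Reagents that add atoms: chlorotri(propan-2-yl)silane, CC(C)[Si](Cl)(C(C)C)C(C)C
Why: Silyl ether formation; the bulky O-silyl group masks the phenol and does not direct lithiation, so that step 4 is steered by the two methoxy groups.

Step 3
Reactants: 4 (2R)-2-methylbutanoic acid
Product: 6 (2R)-N-methoxy-N,2-dimethylbutanamide, via acyl imidazole 5 (not isolated)
Conditions: 1,1′-carbonyldiimidazole, CH2Cl2, 0 → 25 °C; then MeNH(OMe)·HCl, 25 °C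
Reagents that add atoms: N,O-dimethylhydroxylamine hydrochloride, CNOC.Cl
Why: Amide formation through the acyl imidazole gives the Weinreb amide under nearly neutral conditions, so the stereocenter taken from the chiral pool should not epimerize.

Step 4
Reactants: 3 (3,5-dimethoxy-2-methylphenoxy)tri(propan-2-yl)silane; 6 (2R)-N-methoxy-N,2-dimethylbutanamide
Product: 8 (2R)-1-{2,6-dimethoxy-3-methyl-4-[tri(propan-2-yl)silyloxy]phenyl}-2-methylbutan-1-one, via aryllithium 7 (not isolated)
Conditions: n-BuLi, THF, 0 → 25 °C; then 6, −78 → 0 °C; 1 M HCl (cold)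
Reagents that add atoms: none
Why: Directed ortho-metalation at the position flanked by both methoxy groups, then Weinreb ketone synthesis: the chelated tetrahedral adduct stops over-addition and holds the α-stereocenter until work-up.

Step 5
Reactants: 8 (2R)-1-{2,6-dimethoxy-3-methyl-4-[tri(propan-2-yl)silyloxy]phenyl}-2-methylbutan-1-one
Product: 9 (2R)-1-(4-hydroxy-2,6-dimethoxy-3-methylphenyl)-2-methylbutan-1-one
Conditions: Bu4NF, AcOH, THF, 0 °C
Reagents that add atoms: none
Why: Fluoride-induced desilylation, buffered with acetic acid so that the phenoxide does not epimerize the α-branched ketone.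

Step 6
Reactants: 9 (2R)-1-(4-hydroxy-2,6-dimethoxy-3-methylphenyl)-2-methylbutan-1-one
Product: 10 (2R)-1-{3-[(dimethylamino)methyl]-4-hydroxy-2,6-dimethoxy-5-methylphenyl}-2-methylbutan-1-one
Conditions: CH2O (37 % aq.), Me2NH (40 % aq.), EtOH, 25 °C
Reagents that add atoms: formaldehyde, C=O; dimethylamine, CNC
Why: Mannich reaction at the only unsubstituted ring carbon, which is ortho to the phenol and ortho/para to the methoxy groups.

Step 7
Reactants: 10 (2R)-1-{3-[(dimethylamino)methyl]-4-hydroxy-2,6-dimethoxy-5-methylphenyl}-2-methylbutan-1-one; 11 2,2,5-trimethyl-1,3-dioxane-4,6-dione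
Product: 15 5,7-dimethoxy-3,8-dimethyl-6-[(2R)-2-methylbutanoyl]-3,4-dihydro-2H-chromen-2-one (both C3 epimers), via ortho-quinone methide 12 (not isolated), via Michael adduct 13 (not isolated), via lactone acid 14 (not isolated)
Conditions: AcOH (1.5 equiv), MeCN, 60 °C, N2 sweep; then toluene, 90–110 °C
Reagents that add atoms: none
Why: Acid-assisted loss of dimethylamine gives ortho-quinone methide 12, Michael addition of the Meldrum's acid enol gives 13, and acylation of the phenol by the dioxanedione with loss of acetone, then decarboxylation of the malonic half-ester, closes the lactone; C3 forms as both epimers, which does not matter because step 9 enolizes it.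

Step 8
Reactants: 16 1,1-dimethoxyethene; 17 propanoyl chloride
Product: 18 1,1-dimethoxypent-1-en-3-one
Conditions: Et3N, Et2O, 0 → 25 °C
Reagents that add atoms: none
Why: C-Acylation of the electron-rich ketene acetal by the acid chloride and deprotonation of the resulting oxocarbenium ion by Et3N gives the acylketene acetal.

Step 9
Reactants: 15 5,7-dimethoxy-3,8-dimethyl-6-[(2R)-2-methylbutanoyl]-3,4-dihydro-2H-chromen-2-one; 18 1,1-dimethoxypent-1-en-3-one
Product: 21 (6R)-6-{[2-hydroxy-4,6-dimethoxy-3-methyl-5-((2R)-2-methylbutanoyl)phenyl]methyl}-5-methoxy-2,6-dimethylcyclohex-4-ene-1,3-dione (drawn as the triketone; present as its enol tautomers; C2 not fixed), via lithium enolate 19 (not isolated), via vinylogous ester 20 (not isolated)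
Conditions: LiN(SiMe3)2 (1.1 equiv), threo-1,2-dimethoxy-1,2-diphenylethane (1.3 equiv, antipode chosen for the 6R configuration of 21), toluene, −78 °C; then 18, −78 → 25 °C; 1 M HCl
Reagents that add atoms: none
Why: Proposed new method: the ring of lactone 15 gives a lithium enolate of fixed geometry whose carbon adds to C1 of acylketene acetal 18 and expels methoxide (Michael addition–elimination), which forms the C5–C6 bond of ring A and the quaternary carbon; the lithium methoxide set free then forms the α′-enolate of the ethyl ketone, which attacks the aryl ester carbonyl (Dieckmann-type Claisen condensation), forms the C1–C2 bond, releases the ring-B phenoxide and ends as the stabilized enolate of the vinylogous acid, the thermodynamic sink of the sequence. The closest known reaction types are the Michael–Claisen annulation that gives cyclohexane-1,3-diones and the Hauser–Kraus annulation of lactone anions; what is new is that a chiral diether bound to lithium is asked to differentiate the diastereotopic faces of a tetrasubstituted lactone enolate in this cascade, by analogy with ligand-controlled conjugate additions of lithium ester enolates. Ring A closes in a 6-(enolendo)-exo-trig mode. The quaternary C6 of ring A is the only stereocenter set (the C3 center of 15 is erased on enolization, so both epimers of the lactone converge), and it is controlled by the chiral ligand on lithium; C2 of ring A stays enolized and is set in step 12. The step needs conjugate instead of carbonyl addition, which the reversibility of the 1,2-adduct and the irreversible loss of methoxide should secure, and it needs cyclization from either alkene isomer of 20, which the low rotation barrier of the push–pull double bond should secure. Only one equivalent of strong base is used, so that the hindered sec-butyl aryl ketone should not be enolized.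

Step 10
Reactants: 4 (2R)-2-methylbutanoic acid
Product: 22 (2R)-2-methylbutaneperoxoic acid
Conditions: H2O2 (50 % aq., excess), H2SO4 (cat.), 20 °C; extraction into CH2Cl2, cold aqueous wash, MgSO4; kept as a cold solution behind a shield
Reagents that add atoms: hydrogen peroxide, OO
Why: Acid-catalysed perhydrolysis of an aliphatic carboxylic acid is an equilibrium that excess hydrogen peroxide pushes towards the peroxy acid; nothing enolizes under these conditions, so the α-stereocenter should be retained, and any acid 4 carried along is the coupling partner of step 11.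

Step 11
Reactants: 4 (2R)-2-methylbutanoic acid; 22 (2R)-2-methylbutaneperoxoic acid
Product: 23 bis[(2R)-2-methylbutanoyl] peroxide
Conditions: N,N′-dicyclohexylcarbodiimide, CH2Cl2, −10 → 0 °C; filtration; used cold without concentration to dryness
Reagents that add atoms: none
Why: Carbodiimide coupling: the O-acylisourea of acid 4 is attacked by the terminal oxygen of the peroxy acid, which gives the symmetrical diacyl peroxide from one molecule of each partner; the α-stereocenters are not involved.

Step 12
Reactants: 21 (6R)-6-{[2-hydroxy-4,6-dimethoxy-3-methyl-5-((2R)-2-methylbutanoyl)phenyl]methyl}-5-methoxy-2,6-dimethylcyclohex-4-ene-1,3-dione; 23 bis[(2R)-2-methylbutanoyl] peroxide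
Product: 24 (1R,3R)-3-{[2-hydroxy-4,6-dimethoxy-3-methyl-5-((2R)-2-methylbutanoyl)phenyl]methyl}-4-methoxy-1,3-dimethyl-2,6-dioxocyclohex-4-en-1-yl (2R)-2-methylbutanoate
Conditions: NaH (1.0 equiv), THF, 0 °C; then 23, 0 → 25 °C
Reagents that add atoms: none
Why: Enolate α-acyloxylation: with one equivalent of base only the vinylogous acid of ring A is deprotonated (the phenol is not), its methyl-bearing carbon between the two carbonyls attacks the O–O bond, and it should do so anti to the large arylmethyl group on the neighbouring quaternary carbon, which places the ester trans to that group as in the target.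

Step 13
Reactants: 24 (1R,3R)-3-{[2-hydroxy-4,6-dimethoxy-3-methyl-5-((2R)-2-methylbutanoyl)phenyl]methyl}-4-methoxy-1,3-dimethyl-2,6-dioxocyclohex-4-en-1-yl (2R)-2-methylbutanoate
Product: 25 (1R,3R)-3-{[(5R)-5-hydroxy-2,4-dimethoxy-5-methyl-3-((2R)-2-methylbutanoyl)-6-oxocyclohexa-1,3-dien-1-yl]methyl}-4-methoxy-1,3-dimethyl-2,6-dioxocyclohex-4-en-1-yl (2R)-2-methylbutanoate
Conditions: (R)-2,2′-diiodyl-1,1′-binaphthyl (0.55 equiv; made beforehand from the diiodide and dimethyldioxirane), THF, −40 → 0 °C; aq. NaHCO3
Reagents that add atoms: (R)-2,2′-diiodyl-1,1′-binaphthyl, O=I(=O)c1ccc2ccccc2c1-c1c(I(=O)=O)ccc2ccccc12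
Why: Hydroxylative phenol dearomatization: the phenol binds to pentavalent iodine and oxygen is transferred to the less hindered ortho carbon, the one that carries methyl and not the neopentyl-like CH2, while the axially chiral backbone selects the face so that the (R)-carbinol should result; ring A has no enolizable or oxidizable position left.

Step 14
Reactants: 25 (1R,3R)-3-{[(5R)-5-hydroxy-2,4-dimethoxy-5-methyl-3-((2R)-2-methylbutanoyl)-6-oxocyclohexa-1,3-dien-1-yl]methyl}-4-methoxy-1,3-dimethyl-2,6-dioxocyclohex-4-en-1-yl (2R)-2-methylbutanoate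
Product: 26 Gilluone B, (1R,3R)-3-{[(5R)-4-amino-5-hydroxy-2-methoxy-5-methyl-3-((2R)-2-methylbutanoyl)-6-oxocyclohexa-1,3-dien-1-yl]methyl}-4-methoxy-1,3-dimethyl-2,6-dioxocyclohex-4-en-1-yl (2R)-2-methylbutanoate
Conditions: NH3 (7 M in MeOH), 0 °C, short reaction time
Reagents that add atoms: ammonia, N
Why: Addition–elimination of ammonia on a vinylogous ester: the ring-B carbon next to the carbinol is β to the side-chain ketone and δ to the ring ketone and therefore the most electrophilic enol ether carbon, its product is the hydrogen-bonded vinylogous amide, and the hindered enol ether of ring A and the tertiary ester should survive the short exposure at 0 °C.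

Compound list
1 | 2-hydroxy-4,6-dimethoxybenzaldehyde | COc1cc(O)c(C=O)c(OC)c1 | starting material
2 | 3,5-dimethoxy-2-methylphenol | COc1cc(O)c(C)c(OC)c1 | intermediate
3 | (3,5-dimethoxy-2-methylphenoxy)tri(propan-2-yl)silane | COc1cc(O[Si](C(C)C)(C(C)C)C(C)C)c(C)c(OC)c1 | intermediate
4 | (2R)-2-methylbutanoic acid | CC[C@@H](C)C(=O)O | starting material
5 | (2R)-1-(1H-imidazol-1-yl)-2-methylbutan-1-one (acyl imidazole) | CC[C@@H](C)C(=O)n1ccnc1 | intermediate
6 | (2R)-N-methoxy-N,2-dimethylbutanamide | CC[C@@H](C)C(=O)N(C)OC | intermediate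
7 | {2,6-dimethoxy-3-methyl-4-[tri(propan-2-yl)silyloxy]phenyl}lithium (aryllithium) | [Li]c1c(OC)cc(O[Si](C(C)C)(C(C)C)C(C)C)c(C)c1OC | intermediate
8 | (2R)-1-{2,6-dimethoxy-3-methyl-4-[tri(propan-2-yl)silyloxy]phenyl}-2-methylbutan-1-one | CC[C@@H](C)C(=O)c1c(OC)cc(O[Si](C(C)C)(C(C)C)C(C)C)c(C)c1OC | intermediate
9 | (2R)-1-(4-hydroxy-2,6-dimethoxy-3-methylphenyl)-2-methylbutan-1-one | CC[C@@H](C)C(=O)c1c(OC)cc(O)c(C)c1OC | intermediate
10 | (2R)-1-{3-[(dimethylamino)methyl]-4-hydroxy-2,6-dimethoxy-5-methylphenyl}-2-methylbutan-1-one | CC[C@@H](C)C(=O)c1c(OC)c(CN(C)C)c(O)c(C)c1OC | intermediate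
11 | 2,2,5-trimethyl-1,3-dioxane-4,6-dione | CC1C(=O)OC(C)(C)OC1=O | starting material
12 | 3,5-dimethoxy-2-methyl-6-methylidene-4-[(2R)-2-methylbutanoyl]cyclohexa-2,4-dien-1-one (ortho-quinone methide) | CC[C@@H](C)C(=O)C1=C(OC)C(=C)C(=O)C(C)=C1OC | intermediate
13 | 5-{[2-hydroxy-4,6-dimethoxy-3-methyl-5-((2R)-2-methylbutanoyl)phenyl]methyl}-2,2,5-trimethyl-1,3-dioxane-4,6-dione (Michael adduct) | CC[C@@H](C)C(=O)c1c(OC)c(CC2(C)C(=O)OC(C)(C)OC2=O)c(O)c(C)c1OC | intermediate
14 | 5,7-dimethoxy-3,8-dimethyl-6-[(2R)-2-methylbutanoyl]-2-oxo-3,4-dihydro-2H-chromene-3-carboxylic acid (lactone acid) | CC[C@@H](C)C(=O)c1c(OC)c(C)c2OC(=O)C(C)(C(=O)O)Cc2c1OC | intermediate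
15 | 5,7-dimethoxy-3,8-dimethyl-6-[(2R)-2-methylbutanoyl]-3,4-dihydro-2H-chromen-2-one (both C3 epimers) | CC[C@@H](C)C(=O)c1c(OC)c(C)c2OC(=O)C(C)Cc2c1OC | intermediate
16 | 1,1-dimethoxyethene | C=C(OC)OC | starting material
17 | propanoyl chloride | CCC(=O)Cl | starting material
18 | 1,1-dimethoxypent-1-en-3-one | CCC(=O)C=C(OC)OC | intermediate
19 | lithium 5,7-dimethoxy-3,8-dimethyl-6-[(2R)-2-methylbutanoyl]-4H-chromen-2-olate (lithium enolate) | CC[C@@H](C)C(=O)c1c(OC)c(C)c2OC(O[Li])=C(C)Cc2c1OC | intermediate
20 | (3R)-5,7-dimethoxy-3-(1-methoxy-3-oxopent-1-en-1-yl)-3,8-dimethyl-6-[(2R)-2-methylbutanoyl]-3,4-dihydro-2H-chromen-2-one (vinylogous ester, alkene isomers) | CC[C@@H](C)C(=O)c1c(OC)c(C)c2OC(=O)[C@@](C)(C(OC)=CC(=O)CC)Cc2c1OC | intermediate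
21 | (6R)-6-{[2-hydroxy-4,6-dimethoxy-3-methyl-5-((2R)-2-methylbutanoyl)phenyl]methyl}-5-methoxy-2,6-dimethylcyclohex-4-ene-1,3-dione | CC1C(=O)C=C(OC)[C@@](C)(Cc2c(O)c(C)c(OC)c(C(=O)[C@H](C)CC)c2OC)C1=O | intermediate
22 | (2R)-2-methylbutaneperoxoic acid | CC[C@@H](C)C(=O)OO | intermediate
23 | bis[(2R)-2-methylbutanoyl] peroxide | CC[C@@H](C)C(=O)OOC(=O)[C@H](C)CC | intermediate
24 | (1R,3R)-3-{[2-hydroxy-4,6-dimethoxy-3-methyl-5-((2R)-2-methylbutanoyl)phenyl]methyl}-4-methoxy-1,3-dimethyl-2,6-dioxocyclohex-4-en-1-yl (2R)-2-methylbutanoate | CC[C@@H](C)C(=O)O[C@]1(C)C(=O)C=C(OC)[C@@](C)(Cc2c(O)c(C)c(OC)c(C(=O)[C@H](C)CC)c2OC)C1=O | intermediate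
25 | (1R,3R)-3-{[(5R)-5-hydroxy-2,4-dimethoxy-5-methyl-3-((2R)-2-methylbutanoyl)-6-oxocyclohexa-1,3-dien-1-yl]methyl}-4-methoxy-1,3-dimethyl-2,6-dioxocyclohex-4-en-1-yl (2R)-2-methylbutanoate | CC[C@@H](C)C(=O)O[C@]1(C)C(=O)C=C(OC)[C@@](C)(CC2=C(OC)C(C(=O)[C@H](C)CC)=C(OC)[C@@](C)(O)C2=O)C1=O | intermediate
26 | Gilluone B | CC[C@@H](C)C(=O)O[C@]1(C)C(=O)C=C(OC)[C@@](C)(CC2=C(OC)C(C(=O)[C@H](C)CC)=C(N)[C@@](C)(O)C2=O)C1=O | target

Total steps: 14. Longest linear sequence: 10 steps (1, 2, 4, 5, 6, 7, 9, 12, 13, 14).

Steps most likely to fail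

Step 9. What may go wrong: the ligand-bound lithium aggregate may discriminate poorly between the two faces of the lactone enolate, so that the quaternary carbon forms with low selectivity; carbonyl addition and enolization of the aryl ketone are secondary risks. Fallback (known chemistry; sets out from 15, returns at 24): the annulation of 15 with 18 is run with LiN(SiMe3)2 alone, as a plain Michael addition–elimination/Dieckmann sequence. This should give 21 mixed with its C6 epimer, (6S)-6-{[2-hydroxy-4,6-dimethoxy-3-methyl-5-((2R)-2-methylbutanoyl)phenyl]methyl}-5-methoxy-2,6-dimethylcyclohex-4-ene-1,3-dione F1. The mixture is acyloxylated with 23 as in step 12, anti to the arylmethyl group in both series, which should give 24 and (1S,3S)-3-{[2-hydroxy-4,6-dimethoxy-3-methyl-5-((2R)-2-methylbutanoyl)phenyl]methyl}-4-methoxy-1,3-dimethyl-2,6-dioxocyclohex-4-en-1-yl (2R)-2-methylbutanoate F2. These two are diastereomers, because both ring-A centers are inverted against the two fixed (R)-sec-butyl groups, and are separated by chromatography; the route continues from 24.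

Step 13. What may go wrong: oxygen may be transferred to the CH2-bearing ortho carbon or to the wrong face of the methyl-bearing one, and the dienone may be oxidized further. Fallback (sets out from 24, returns at 25): the oxidant class is changed from an iodane to a copper–dioxygen complex. The phenolate of 24 (iPr2NEt) is treated with [Cu(CH3CN)4]PF6 (monovalent copper), sparteine (of the handedness that gives 25) and O2 in CH2Cl2 at −78 °C, an enantioselective oxidative dearomatization in which the bulky chiral copper–oxygen species is delivered from the phenolate oxygen to the less hindered ortho carbon. No new compound is made on the way.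

Step 12. What may go wrong: the enolate may attack the peroxide from the face syn to the arylmethyl group, may be O-acylated, or oxidation may occur at the phenol; the α-branched diacyl peroxide may also decompose before it is consumed. Fallback (sets out from 21, returns at 24): oxygen and acyl group are introduced separately. Davis oxidation of the sodium enolate of 21 with 3-phenyl-2-(phenylsulfonyl)oxaziridine, a bulkier oxidant that should raise the anti preference, should give (2R,6R)-2-hydroxy-6-{[2-hydroxy-4,6-dimethoxy-3-methyl-5-((2R)-2-methylbutanoyl)phenyl]methyl}-5-methoxy-2,6-dimethylcyclohex-4-ene-1,3-dione F3. Steglich esterification of both hydroxyl groups with acid 4 (N,N′-diisopropylcarbodiimide, 4-(dimethylamino)pyridine) should give (1R,3R)-3-{[4,6-dimethoxy-3-methyl-5-((2R)-2-methylbutanoyl)-2-((2R)-2-methylbutanoyloxy)phenyl]methyl}-4-methoxy-1,3-dimethyl-2,6-dioxocyclohex-4-en-1-yl (2R)-2-methylbutanoate F4. K2CO3 in MeOH at 0 °C then cleaves the aryl ester only and gives 24.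

Further compounds
F1 | step 9 | (6S)-6-{[2-hydroxy-4,6-dimethoxy-3-methyl-5-((2R)-2-methylbutanoyl)phenyl]methyl}-5-methoxy-2,6-dimethylcyclohex-4-ene-1,3-dione | CC1C(=O)C=C(OC)[C@](C)(Cc2c(O)c(C)c(OC)c(C(=O)[C@H](C)CC)c2OC)C1=O
F2 | step 9 | (1S,3S)-3-{[2-hydroxy-4,6-dimethoxy-3-methyl-5-((2R)-2-methylbutanoyl)phenyl]methyl}-4-methoxy-1,3-dimethyl-2,6-dioxocyclohex-4-en-1-yl (2R)-2-methylbutanoate | CC[C@@H](C)C(=O)O[C@@]1(C)C(=O)C=C(OC)[C@](C)(Cc2c(O)c(C)c(OC)c(C(=O)[C@H](C)CC)c2OC)C1=O
F0 | step 13 | none | none
F3 | step 12 | (2R,6R)-2-hydroxy-6-{[2-hydroxy-4,6-dimethoxy-3-methyl-5-((2R)-2-methylbutanoyl)phenyl]methyl}-5-methoxy-2,6-dimethylcyclohex-4-ene-1,3-dione | C[C@@]1(O)C(=O)C=C(OC)[C@@](C)(Cc2c(O)c(C)c(OC)c(C(=O)[C@H](C)CC)c2OC)C1=O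
F4 | step 12 | (1R,3R)-3-{[4,6-dimethoxy-3-methyl-5-((2R)-2-methylbutanoyl)-2-((2R)-2-methylbutanoyloxy)phenyl]methyl}-4-methoxy-1,3-dimethyl-2,6-dioxocyclohex-4-en-1-yl (2R)-2-methylbutanoate | CC[C@@H](C)C(=O)O[C@]1(C)C(=O)C=C(OC)[C@@](C)(Cc2c(OC(=O)[C@H](C)CC)c(C)c(OC)c(C(=O)[C@H](C)CC)c2OC)C1=O
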